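(All runs were generated by integration for an exercise.)

It is easy to say what goes into these flasks: starting material at a chosen charge, and gas held over it at one saturation value.

| setting | north-west | east | beta | zeta |
|---|---|---|---|---|
| starting material | 11 mM | 44 mM | 22 mM | 22 mM |
| gas phase | 2.9 mM (held) | 2.9 mM (held) | 2.9 mM (held) | 2.9 mM (held) |
| remark | run made earlier | run made earlier |  |  |
| time |  |  | 25 min | 20 min |

| run | time / min | starting material / % | side product / % | target / % |
|---|---|---|---|---|
| north-west | 3.00 | 76 | 3 | 18 |
| north-west | 6.00 | 61 | 11 | 37 |
| north-west | 8.00 | 50 | 9 | 45 |
| north-west | 12.0 | 31 | 19 | 52 |
| north-west | 15.0 | 22 | 21 | 53 |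
| north-west | 20.0 | 8 | 21 | 67 |
| east | 1.00 | 96 | 0 | 8 |
| east | 3.00 | 79 | 8 | 12 |
| east | 6.00 | 59 | 18 | 24 |
| east | 8.00 | 48 | 28 | 27 |
| east | 12.0 | 27 | 42 | 30 |
| east | 15.0 | 23 | 46 | 35 |
| east | 20.0 | 9 | 52 | 35 |

(each reading ± 2 percentage points)

- percentages count the starting material that a species holds: one side product counts as two
- at the start none of the gas is dissolved
- reactions considered so far: gas phase <-> dissolved gas; starting material + dissolved gas -> target; 2 dissolved gas -> self-condensation product; starting material + target -> side product

1. which of these there is most of at the end, counted by the starting material in it, beta (starting material / target / side product)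
2. which of these there is most of at the end, counted by the starting material in it, zeta (starting material / target / side product)
3. how much there is at the end of the one of these that leads, in percent of the starting material charged: beta
4. how much there is at the end of the one of these that leads, in percent of the starting material charged: zeta

I follow the run slowly. At the first instant none of the gas is dissolved, so dissolving is the one step with its partners present, and starting material stands at its full charge.

By 8.00 min the north-west run keeps 50% of its starting material and the east run 48%, although their charges differ by a factor of 4.00. Within the scatter of these readings the fraction lost hardly moves with the charge, which is how a pseudo-first-order fall reads. Target is now present too, and it meets starting material: the east run holds 28% side product, more than the 9% of the north-west run.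

By 20.0 min the two runs keep 8% and 9% of starting material, so I turn to how the rest is split. I call x the side product over the target at that time, and I work in logarithms to base ten. The power n, the slope of the logarithm of x against the logarithm of c(starting material) charged, is a reading from two scattered runs and comes out like this:

x, north-west = 0.313, logarithm −0.504

x, east = 1.49, logarithm 0.172

n = 1.12

For zeta, charged with 22 mM, this gives:

x = 0.682

starting material left, taken as the mean of the two runs = 8.50%

target = 54.4%

Since x lies below one and starting material is less than target, I expect target to lead in zeta. Beta stands for 25 min, past my last readings, and I expect the same leader there.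

The forecast names target for beta at 56% and target for zeta at 54%, holding that the “main step is pseudo-first-order”.

The flasks give target at 53.7% in beta and target at 51.8% in zeta.

    gas phase ⇌ dissolved gas, rate k1*(csat - [dissolved gas]) (kL = 0.0400 s⁻¹)
    starting material + dissolved gas → target (k = 1.29 L mol⁻¹ s⁻¹)
    2 dissolved gas → self-condensation product (k = 25.3 L mol⁻¹ s⁻¹)
    starting material + target → side product (k = 0.0589 L mol⁻¹ s⁻¹)

Zeta holds 37.4% side product at 20 min, so its x is 0.722 beside my 0.682. The neighbour of zeta charged with 13 mM is read at the same time and keeps 12.2% of its starting material. With n = 1.12, I reckon its x as 0.378, which puts target at 63.7%. That flask holds 61.7% target.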